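Retrosynthesis cuts, in this order: the O6–acyl ester bond (to (2E,4E,6E)-octa-2,4,6-trienoic acid), the C12 aldehyde oxygen (back to the C8 methyl group), C1–C2 of ring A (metathesis, then saturation), and C5–C6 plus C9–C10 of ring B in one [4+2] step.
Enabling feature: in ring B the C6 oxygen and the C9 carboxyl carbon C11 stand cis-1,4 (both β) across C7=C8, and C9 also bears OH. O6–C11 is therefore the lactone bridge of a 2-oxabicyclo[2.2.2]oct-5-en-3-one. This is the adduct of 3-hydroxy-4-methyl-2-pyrone (O1, C2, C3, C4, C5, C6 = O6, C11, C9, C8, C7, C6; 4-CH3 = C12) with a C5=C10 alkene.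
Forward: ring B closes first as the carbocycle of the bridged lactone and hydroxide cuts the bridge. Ring A then closes by metathesis at C1=C2 and is saturated, C12 is oxidised, and the trienoate is attached last.
Stereochemistry: C5, C6, C9 and C10 all arise in the cycloaddition. The bridge makes C6–O and C9–C11 cis, the E-enal puts C1 and C4 trans, the formyl group goes endo, and the chiral primary amine sets the absolute sense. No later step touches a stereocentre; the three E alkenes come from (2E,4E)-hexadienal and an E-selective olefination.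

Key step: step 7

Remark on numbering: drimane numbering (C1–C15) is used for the carbons of all intermediates; α/β refer to the usual drimane drawing (C10 methyl β).
Assumption: the sense of induction for this new dienophile class cannot be derived from precedent. Whichever pseudoenantiomer of the cinchona amine delivers the (1R,4R,7S,8S) adduct is taken.

Step 1
Reactants: 1 2,2-dimethylpent-4-enal; 2 2-(triphenylphosphoranylidene)propanal
Product: 3 (E)-2,4,4-trimethylhepta-2,6-dienal
Conditions: PhMe, 110 °C (sealed tube), 48 h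
Reagents that add atoms: none
Why: Wittig olefination with a formyl-stabilised ylide should give the E-trisubstituted enal (CHO trans to the tert-alkyl group); aldehyde 1 cannot enolise, and the α-branched product enal is a poorer partner for a second olefination.

Step 2
Reactants: 4 diethyl oxalpropionate (diethyl 2-methyl-3-oxobutanedioate); 5 allyl bromide
Product: 6 diethyl 2-allyl-2-methyl-3-oxobutanedioate (racemic)
Conditions: K2CO3, acetone, reflux
Reagents that add atoms: none
Why: SN2 C-alkylation of a soft, doubly activated enolate with an allylic halide; any O-allyl enol ether should converge on 6 by Claisen rearrangement on heating, and the racemic centre is erased when the pyrone forms.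

Step 3
Reactants: 6 diethyl 2-allyl-2-methyl-3-oxobutanedioate
Product: 8 3-methyl-2-oxohex-5-enoic acid (racemic), via 2-allyl-2-methyl-3-oxobutanedioic acid 7 (not isolated)
Conditions: 10% aq H2SO4, reflux
Reagents that add atoms: water, O
Why: Acid hydrolysis of both esters and decarboxylation of the β-keto acid (ketonic cleavage of an oxalacetic ester) is the classical route to α-keto acids; acid instead of base avoids retro-Claisen loss of the oxalyl group.

Step 4
Reactants: 8 3-methyl-2-oxohex-5-enoic acid
Product: 10 3-methyl-2,5-dioxopentanoic acid (racemic, used crude), via the secondary ozonide 3-methyl-2-oxo-4-(1,2,4-trioxolan-3-yl)butanoic acid 9 (not isolated)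
Conditions: O3, CH2Cl2, −78 °C (Sudan III end point); then Me2S, −78 °C → rt
Reagents that add atoms: ozone, [O-][O+]=O
Why: Ozonolysis with reductive work-up cleaves the only C=C bond; the indicator spares the small enol content, and the cold sulfide quench leaves no peroxide that could decarboxylate the α-keto acid.

Step 5
Reactants: 10 3-methyl-2,5-dioxopentanoic acid
Product: 12 3-acetoxy-4-methyl-2H-pyran-2-one, via 4-methyl-2-oxo-5,6-dihydro-2H-pyran-3,6-diyl diacetate 11 (not isolated)
Conditions: Ac2O, Et3N, DMAP (cat.), CH2Cl2, 0 → 40 °C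
Reagents that add atoms: acetic anhydride, CC(=O)OC(C)=O
Why: Dehydrative enol-lactonisation of a δ-oxo acid under acylating, non-acidic conditions, the way 2-keto-3-deoxy aldaric acids give 3-acetoxy-2-pyrones: the enol oxygen is capped as acetate, so only the carboxyl oxygen can add to the aldehyde, and base-induced vinylogous E1cB loss of AcOH from 11 gives the pyrone instead of the acid-catalysed Paal–Knorr furoic acid.

Step 6
Reactants: 12 3-acetoxy-4-methyl-2H-pyran-2-one
Product: 13 3-hydroxy-4-methyl-2H-pyran-2-one
Conditions: NH4OAc (cat.), MeOH–H2O 4:1, rt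
Reagents that add atoms: none
Why: Neutral transesterification of an activated, phenol-type enol acetate should free the hydroxyl group without methanolysis of the pyrone lactone.

Step 7
Reactants: 3 (E)-2,4,4-trimethylhepta-2,6-dienal; 13 3-hydroxy-4-methyl-2H-pyran-2-one
Product: 15 (1R,4R,7S,8S)-5,8-dimethyl-7-(2-methylpent-4-en-2-yl)-3-oxo-4-(trimethylsilyloxy)-2-oxabicyclo[2.2.2]oct-5-ene-8-carbaldehyde (formyl and C5–H on the C7=C8 side, C10 methyl and C4 branch on the lactone side), via the free bridgehead carbinol (1R,4R,7S,8S)-4-hydroxy-5,8-dimethyl-7-(2-methylpent-4-en-2-yl)-3-oxo-2-oxabicyclo[2.2.2]oct-5-ene-8-carbaldehyde 14 (not isolated)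
Conditions: 9-amino-9-deoxy-epi-quinine or 9-amino-9-deoxy-epi-quinidine (20 mol %, using the pseudoenantiomer that gives (1R,4R,7S,8S)-14), TFA (40 mol %), CH2Cl2 (2 M), 0.9 GPa, 25 °C, 72 h; then N-(trimethylsilyl)imidazole, CH2Cl2, 0 °C → rt
Reagents that add atoms: N-(trimethylsilyl)imidazole, C[Si](C)(C)n1ccnc1
Why: Proposed new method: the primary amine condenses with 3 to an iminium ion while the quinuclidine site holds 13 as a hydrogen-bonded pyronate, the unhindered pyrone C6–H carbon adds to the β-carbon C5, the resulting enamine carbon C10 closes onto C9 (asynchronous [4+2], Michael then aldol), hydrolysis frees 14, and silylation of the bridgehead carbinol shuts off retro-aldol/retro-Michael reversal. The closest known reaction types are the cinchona-amine-catalysed asymmetric Diels–Alder reactions of 3-hydroxy-2-pyrones with enones and α-substituted acrylic dienophiles, primary-amine iminium activation of α-branched enals, and hyperbaric iminium catalysis of congested acceptors; new is the α-methyl, β-tert-alkyl enal. One ring closes: ring B (C5–C6–C7–C8–C9–C10) forms as a six-membered carbocycle by intermolecular suprafacial [4+2] addition across pyrone C3/C6, its second bond being a 6-(enolexo)-exo-trig aldol-type closure, inside a 2-oxabicyclo[2.2.2]octenone whose O–C(=O) bridge is the old pyrone lactone. C6 and C9 are cis because the bridge ties O6 to C11; C5 and C10 carry the C4 branch and the methyl group on the same side because the E geometry of 3 is transferred; formyl and C5–H lie over C7=C8 because the iminium carbon goes endo while the tert-alkyl group takes the exo position over the unsubstituted ring oxygen; and the absolute sense follows from the pyrone face left open in the two-point-bound catalyst complex. The step needs C10-to-C9 regiochemistry (secured by the donor oxygen on C9 and the acceptor on C10), endo selectivity, one diene face, and closure faster than rotation about C5–C10; the first bond joins two CH carbons, so the hindered enal should be slow rather than blocked, which is why pressure is applied.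

Step 8
Reactants: 15 silylated bridged lactone aldehyde
Product: 16 (1R,4R,7S,8S)-5,8-dimethyl-7-(2-methylpent-4-en-2-yl)-4-(trimethylsilyloxy)-8-vinyl-2-oxabicyclo[2.2.2]oct-5-en-3-one
Conditions: Ph3PCH3Br, KHMDS, THF, 0 °C; then 15, −78 → 0 °C
Reagents that add atoms: methyltriphenylphosphonium bromide, C[P+](c1ccccc1)(c1ccccc1)c1ccccc1.[Br-]
Why: Wittig methylenation of a non-enolisable aldehyde: the capped carbinol rules out retro-aldol cleavage, the aldehyde is far more electrophilic than the lactone, and the low temperature keeps the endo-vinyl/C7=C8 1,5-diene well below any siloxy-Cope threshold.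

Step 9
Reactants: 16 vinyl bridged lactone silyl ether
Product: 17 (1R,4R,5S,6S)-1,4-dihydroxy-2,6-dimethyl-5-(2-methylpent-4-en-2-yl)-6-vinylcyclohex-2-ene-1-carboxylic acid
Conditions: LiOH·H2O, THF–MeOH–H2O 3:1:1, 0 °C → rt; then 1 M HCl to pH 3, 0 °C
Reagents that add atoms: lithium hydroxide, [Li+].[OH-]
Why: Saponification (acyl–oxygen cleavage) of the strained bridged δ-lactone is irreversible as the carboxylate and leaves the C6–O bond and its configuration untouched; the trimethylsilyl ether falls off in the same basic methanol and acidic work-up.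

Step 10
Reactants: 17 ring-opened hydroxy acid diene
Product: 18 6β,9α-dihydroxydrima-1,7-dien-11-oic acid ((5S,6R,9R,10S), trans-fused, 5α-H, 10β-CH3)
Conditions: Hoveyda–Grubbs II (5 mol %), 1,4-benzoquinone (10 mol %), PhMe (5 mM), 60 °C
Reagents that add atoms: none
Why: Ring-closing metathesis: the catalyst loads on the unhindered allyl terminus and closes onto the neopentyl vinyl group, which in the half-chair of 17 is trans-diequatorial and gauche to the C4 branch, so ring A should close trans-fused with the trisubstituted C7=C8 inert.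

Step 11
Reactants: 18 6β,9α-dihydroxydrima-1,7-dien-11-oic acid
Product: 19 6β,9α-dihydroxydrim-7-en-11-oic acid ((5S,6R,9R,10S))
Conditions: 2-nitrobenzenesulfonohydrazide, Et3N, CH2Cl2, rt (repeated charges)
Reagents that add atoms: none
Why: Diimide reduction falls off steeply with alkene substitution, so the cis-disubstituted C1=C2 is saturated and the trisubstituted C7=C8 stays; doing this before any heating also removes the C1=C2/C7=C8 hydroxy-1,5-diene motif.

Step 12
Reactants: 19 6β,9α-dihydroxydrim-7-en-11-oic acid
Product: 20 2-(trimethylsilyl)ethyl 6β,9α-dihydroxydrim-7-en-11-oate ((5S,6R,9R,10S))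
Conditions: 2-(trimethylsilyl)ethyl 2,2,2-trichloroacetimidate, PhMe, 100 °C
Reagents that add atoms: 2-(trimethylsilyl)ethyl 2,2,2-trichloroacetimidate, C[Si](C)(C)CCOC(=N)C(Cl)(Cl)Cl
Why: Promoter-free imidate esterification is an O-alkylation of the carboxylate, so the congestion around C11 does not matter, and only the carboxylic acid is acidic enough to activate the imidate, which leaves both alcohols free.

Step 13
Reactants: 20 drimene diol silylethyl ester
Product: 21 2-(trimethylsilyl)ethyl 6β,9α,12-trihydroxydrim-7-en-11-oate ((5S,6R,9S,10S))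
Conditions: SeO2 (0.3 equiv), t-BuOOH (3 equiv), CH2Cl2, 0 °C → rt
Reagents that add atoms: tert-butyl hydroperoxide, CC(C)(C)OO (terminal oxidant; its oxygen is delivered through selenium dioxide, O=[Se]=O)
Why: Catalytic SeO2 allylic oxidation (ene reaction at C7, then [2,3]-shift) acts at the more substituted alkene end, where C9 has no hydrogen, so only the C8 methyl group can react, as established on drim-7-enes; any enal formed directly converges in step 14, and the oxidation precedes acylation to spare the triene.

Step 14
Reactants: 21 triol silylethyl ester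
Product: 22 2-(trimethylsilyl)ethyl 6β,9α-dihydroxy-12-oxodrim-7-en-11-oate ((5S,6R,9S,10S))
Conditions: TEMPO (10 mol %), PhI(OAc)2, CH2Cl2, rt
Reagents that add atoms: none
Why: Oxoammonium (TEMPO/PhI(OAc)2) oxidation takes primary allylic alcohols far faster than the axial, flanked secondary C6 carbinol, which a manganese dioxide finish could also attack.

Step 15
Reactants: 23 (2E,4E)-hexa-2,4-dienal; 24 triethyl phosphonoacetate
Product: 25 ethyl (2E,4E,6E)-octa-2,4,6-trienoate
Conditions: LiCl, DBU, MeCN, 0 °C → rt
Reagents that add atoms: none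
Why: Horner–Wadsworth–Emmons olefination under mild Masamune–Roush conditions is E-selective and leaves the two existing E alkenes unchanged.

Step 16
Reactants: 25 ethyl (2E,4E,6E)-octa-2,4,6-trienoate
Product: 26 (2E,4E,6E)-octa-2,4,6-trienoic acid
Conditions: LiOH, THF–MeOH–H2O, rt; then 1 M HCl
Reagents that add atoms: lithium hydroxide, [Li+].[OH-]
Why: Saponification of an unhindered conjugated ester proceeds without alkene isomerisation.

Step 17
Reactants: 22 C12 enal diol ester; 26 (2E,4E,6E)-octa-2,4,6-trienoic acid
Product: 28 2-(trimethylsilyl)ethyl 9α-hydroxy-6β-[(2E,4E,6E)-octa-2,4,6-trienoyloxy]-12-oxodrim-7-en-11-oate ((5S,6R,9S,10S)), via (2E,4E,6E)-octa-2,4,6-trienoic 2,4,6-trichlorobenzoic anhydride 27 (not isolated)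
Conditions: 2,4,6-Cl3C6H2COCl, Et3N, PhMe, rt; then 22, DMAP, PhMe, rt → 50 °C
Reagents that add atoms: 2,4,6-trichlorobenzoyl chloride, O=C(Cl)c1c(Cl)cc(Cl)cc1Cl (its acyl group stands only in 27)
Why: Yamaguchi esterification: DMAP picks the less hindered trienoyl carbonyl of 27 and transfers it to the secondary C6 hydroxyl with retention at C6, the tertiary C9 hydroxyl being inert.

Step 18
Reactants: 28 silylethyl ester of the target
Product: 29 ustusoic acid B, (5S,6R,9S,10S)-9α-hydroxy-6β-[(2E,4E,6E)-octa-2,4,6-trienoyloxy]-12-oxodrim-7-en-11-oic acid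
Conditions: TBAF, THF, 0 °C; then cold 0.5 M HCl to pH 3
Reagents that add atoms: none
Why: Fluoride attacks silicon, remote from the congested C11, and the silylethyl ester fragments to carboxylate, ethylene and Me3SiF at a temperature at which the trienoate, the enal and the tertiary carbinol should persist.

Compound list
1 | 2,2-dimethylpent-4-enal | C=CCC(C)(C)C=O | starting material
2 | 2-(triphenylphosphoranylidene)propanal | CC(C=O)=P(c1ccccc1)(c1ccccc1)c1ccccc1 | starting material
3 | (E)-2,4,4-trimethylhepta-2,6-dienal | O=C/C(C)=C/C(C)(C)CC=C | intermediate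
4 | diethyl oxalpropionate | CCOC(=O)C(=O)C(C)C(=O)OCC | starting material
5 | allyl bromide | C=CCBr | starting material
6 | diethyl 2-allyl-2-methyl-3-oxobutanedioate (racemic) | CCOC(=O)C(=O)C(C)(CC=C)C(=O)OCC | intermediate
7 | 2-allyl-2-methyl-3-oxobutanedioic acid (not isolated) | OC(=O)C(=O)C(C)(CC=C)C(=O)O | intermediate
8 | 3-methyl-2-oxohex-5-enoic acid (racemic) | C=CCC(C)C(=O)C(=O)O | intermediate
9 | 3-methyl-2-oxo-4-(1,2,4-trioxolan-3-yl)butanoic acid (ozonide, not isolated) | OC(=O)C(=O)C(C)CC1OCOO1 | intermediate
10 | 3-methyl-2,5-dioxopentanoic acid (racemic) | O=CCC(C)C(=O)C(=O)O | intermediate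
11 | 4-methyl-2-oxo-5,6-dihydro-2H-pyran-3,6-diyl diacetate (not isolated) | CC(=O)OC1CC(C)=C(OC(C)=O)C(=O)O1 | intermediate
12 | 3-acetoxy-4-methyl-2H-pyran-2-one | CC(=O)OC1=C(C)C=COC1=O | intermediate
13 | 3-hydroxy-4-methyl-2H-pyran-2-one | CC1=C(O)C(=O)OC=C1 | intermediate
14 | (1R,4R,7S,8S)-4-hydroxy-5,8-dimethyl-7-(2-methylpent-4-en-2-yl)-3-oxo-2-oxabicyclo[2.2.2]oct-5-ene-8-carbaldehyde (not isolated) | O1[C@@H]2C=C(C)[C@](O)(C1=O)[C@@](C)(C=O)[C@@H]2C(C)(C)CC=C | intermediate
15 | trimethylsilyl ether of 14 | O1[C@@H]2C=C(C)[C@](O[Si](C)(C)C)(C1=O)[C@@](C)(C=O)[C@@H]2C(C)(C)CC=C | intermediate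
16 | (1R,4R,7S,8S)-5,8-dimethyl-7-(2-methylpent-4-en-2-yl)-4-(trimethylsilyloxy)-8-vinyl-2-oxabicyclo[2.2.2]oct-5-en-3-one | O1[C@@H]2C=C(C)[C@](O[Si](C)(C)C)(C1=O)[C@@](C)(C=C)[C@@H]2C(C)(C)CC=C | intermediate
17 | (1R,4R,5S,6S)-1,4-dihydroxy-2,6-dimethyl-5-(2-methylpent-4-en-2-yl)-6-vinylcyclohex-2-ene-1-carboxylic acid | O[C@@H]1C=C(C)[C@](O)(C(=O)O)[C@@](C)(C=C)[C@@H]1C(C)(C)CC=C | intermediate
18 | 6β,9α-dihydroxydrima-1,7-dien-11-oic acid | O[C@@H]1C=C(C)[C@](O)(C(=O)O)[C@@]2(C)C=CCC(C)(C)[C@H]12 | intermediate
19 | 6β,9α-dihydroxydrim-7-en-11-oic acid | O[C@@H]1C=C(C)[C@](O)(C(=O)O)[C@@]2(C)CCCC(C)(C)[C@H]12 | intermediate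
20 | 2-(trimethylsilyl)ethyl 6β,9α-dihydroxydrim-7-en-11-oate | O[C@@H]1C=C(C)[C@](O)(C(=O)OCC[Si](C)(C)C)[C@@]2(C)CCCC(C)(C)[C@H]12 | intermediate
21 | 2-(trimethylsilyl)ethyl 6β,9α,12-trihydroxydrim-7-en-11-oate | O[C@@H]1C=C(CO)[C@](O)(C(=O)OCC[Si](C)(C)C)[C@@]2(C)CCCC(C)(C)[C@H]12 | intermediate
22 | 2-(trimethylsilyl)ethyl 6β,9α-dihydroxy-12-oxodrim-7-en-11-oate | O[C@@H]1C=C(C=O)[C@](O)(C(=O)OCC[Si](C)(C)C)[C@@]2(C)CCCC(C)(C)[C@H]12 | intermediate
23 | (2E,4E)-hexa-2,4-dienal | C/C=C/C=C/C=O | starting material
24 | triethyl phosphonoacetate | CCOC(=O)CP(=O)(OCC)OCC | starting material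
25 | ethyl (2E,4E,6E)-octa-2,4,6-trienoate | C/C=C/C=C/C=C/C(=O)OCC | intermediate
26 | (2E,4E,6E)-octa-2,4,6-trienoic acid | C/C=C/C=C/C=C/C(=O)O | intermediate
27 | (2E,4E,6E)-octa-2,4,6-trienoic 2,4,6-trichlorobenzoic anhydride (not isolated) | C/C=C/C=C/C=C/C(=O)OC(=O)c1c(Cl)cc(Cl)cc1Cl | intermediate
28 | 2-(trimethylsilyl)ethyl ester of ustusoic acid B | C/C=C/C=C/C=C/C(=O)O[C@@H]1C=C(C=O)[C@](O)(C(=O)OCC[Si](C)(C)C)[C@@]2(C)CCCC(C)(C)[C@H]12 | intermediate
29 | ustusoic acid B | C/C=C/C=C/C=C/C(=O)O[C@@H]1C=C(C=O)[C@](O)(C(=O)O)[C@@]2(C)CCCC(C)(C)[C@H]12 | target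

Total step count: 18
Longest linear sequence: 15 steps (from 4 through steps 2–14, 17 and 18 to 29)

Steps most likely to fail

Step 7.
- What may go wrong: the iminium ion of the α-methyl, β-tert-alkyl enal may be too congested for the first C5–C6 bond to form. The adduct may revert by retro-aldol/retro-Michael cleavage before it is trapped. Endo/exo or facial selectivity may be poor.
- Fallback: cationic polyene cyclisation in place of the cycloaddition, all steps of known types. It sets out from 24, bypasses steps 1–12, and comes back at 20.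
- Horner–Wadsworth–Emmons olefination of commercial (E)-geranylacetone with 24 (NaH, THF) and chromatographic removal of the 2Z isomer gives ethyl (2E,6E)-farnesoate F1. Saponification (KOH, aq EtOH) gives (2E,6E)-farnesoic acid F2.
- Low-temperature superacid cyclisation (FSO3H, 2-nitropropane, −78 °C) through a chair–chair transition state should give racemic drim-7-en-11-oic acid with the trans ring fusion and the equatorial carboxyl group. Classical resolution through the salt with one enantiomer of 1-phenylethylamine delivers (5S,9S,10S)-drim-7-en-11-oic acid F3.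
- O-Alkylation with the imidate of step 12 gives 2-(trimethylsilyl)ethyl drim-7-en-11-oate F4.
- Deprotonation at C9 (KHMDS, THF, −78 °C) and oxidation of the dienolate with 2-(phenylsulfonyl)-3-phenyloxaziridine, from the α face opposite the axial C10 methyl group, gives 2-(trimethylsilyl)ethyl 9α-hydroxydrim-7-en-11-oate F5.
- Allylic oxidation of the ring methylene C6 (Rh2(cap)4 cat., t-BuOOH, CH2Cl2) gives 2-(trimethylsilyl)ethyl 9α-hydroxy-6-oxodrim-7-en-11-oate F6.
- Luche reduction (NaBH4, CeCl3, MeOH, −78 °C), with hydride arriving from the α face away from the axial methyl groups on C4 and C10, gives the 6β-alcohol 20.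

Step 5.
- What may go wrong: the 1,4-keto aldehyde may close through the enol oxygen and dehydrate to the furan, enol acetylation may occur with the geometry that cannot lactonise, or the crude acid may oligomerise by aldol reactions.
- Fallback: the ring is closed while C6 is still at the alcohol level, so that no 1,4-dicarbonyl compound ever exists. It sets out from ozonide 9 of step 4 and comes back at 13.
- Ozonide 9 is reduced in the flask with excess NaBH4 (MeOH added, −78 → 0 °C) instead of Me2S. This takes ozonide and ketone down to 2,5-dihydroxy-3-methylpentanoic acid F7.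
- Acid-catalysed lactonisation (TsOH cat., PhMe, azeotropic removal of water) gives 3-hydroxy-4-methyltetrahydro-2H-pyran-2-one F8.
- Swern oxidation gives the α-keto lactone, which rests as its enol 3-hydroxy-4-methyl-5,6-dihydro-2H-pyran-2-one F9.
- IBX dehydrogenation (DMSO, 70 °C) introduces the C4=C5 double bond (pyrone numbering), and tautomerisation of the resulting enedione gives 13.

Step 13.
- What may go wrong: the alkene, deactivated by two allylic hydroxyl groups and the ester, may undergo the ene step too slowly under the mild catalytic conditions. Forcing the reaction may bring over-oxidation of the free C6 allylic carbinol or stalling through selenite ester formation.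
- Fallback: the competing carbinol is masked and the forcing stoichiometric oxidation is used. It sets out from 20 and comes back at 22, so 21 and step 14 drop out.
- Selective silylation of the secondary hydroxyl (TESOTf, 2,6-lutidine, CH2Cl2, −78 °C; the tertiary C9 hydroxyl is left) gives 2-(trimethylsilyl)ethyl 9α-hydroxy-6β-(triethylsilyloxy)drim-7-en-11-oate F10.
- SeO2 (stoichiometric) in 1,4-dioxane at 80 °C, the variant established on drim-7-enes, takes the methyl group directly to 2-(trimethylsilyl)ethyl 9α-hydroxy-12-oxo-6β-(triethylsilyloxy)drim-7-en-11-oate F11.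
- AcOH–THF–H2O at rt removes the triethylsilyl ether without touching the silylethyl ester and gives 22.

Further compounds
F1 | step 7 | ethyl (2E,6E)-farnesoate | CCOC(=O)/C=C(\C)CC/C=C(\C)CCC=C(C)C
F2 | step 7 | (2E,6E)-farnesoic acid | OC(=O)/C=C(\C)CC/C=C(\C)CCC=C(C)C
F3 | step 7 | (5S,9S,10S)-drim-7-en-11-oic acid | C1C=C(C)[C@H](C(=O)O)[C@@]2(C)CCCC(C)(C)[C@H]12
F4 | step 7 | 2-(trimethylsilyl)ethyl drim-7-en-11-oate | C1C=C(C)[C@H](C(=O)OCC[Si](C)(C)C)[C@@]2(C)CCCC(C)(C)[C@H]12
F5 | step 7 | 2-(trimethylsilyl)ethyl 9α-hydroxydrim-7-en-11-oate | C1C=C(C)[C@](O)(C(=O)OCC[Si](C)(C)C)[C@@]2(C)CCCC(C)(C)[C@H]12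
F6 | step 7 | 2-(trimethylsilyl)ethyl 9α-hydroxy-6-oxodrim-7-en-11-oate | O=C1C=C(C)[C@](O)(C(=O)OCC[Si](C)(C)C)[C@@]2(C)CCCC(C)(C)[C@H]12
F7 | step 5 | 2,5-dihydroxy-3-methylpentanoic acid (diastereomer mixture) | OCCC(C)C(O)C(=O)O
F8 | step 5 | 3-hydroxy-4-methyltetrahydro-2H-pyran-2-one (diastereomer mixture) | CC1CCOC(=O)C1O
F9 | step 5 | 3-hydroxy-4-methyl-5,6-dihydro-2H-pyran-2-one | CC1=C(O)C(=O)OCC1
F10 | step 13 | 2-(trimethylsilyl)ethyl 9α-hydroxy-6β-(triethylsilyloxy)drim-7-en-11-oate | CC[Si](CC)(CC)O[C@@H]1C=C(C)[C@](O)(C(=O)OCC[Si](C)(C)C)[C@@]2(C)CCCC(C)(C)[C@H]12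
F11 | step 13 | 2-(trimethylsilyl)ethyl 9α-hydroxy-12-oxo-6β-(triethylsilyloxy)drim-7-en-11-oate | CC[Si](CC)(CC)O[C@@H]1C=C(C=O)[C@](O)(C(=O)OCC[Si](C)(C)C)[C@@]2(C)CCCC(C)(C)[C@H]12
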